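**Strategy.** Everything rests on making the benzene ring of the coumarin, not acylating it. C4a, C5, C6, C7, C8 and C8a carry oxygen on C5, C7 and C8a with the acyl carbon on C8, the imprint of a Claisen-folded tetraketide. In one operation methoxide opens a 6-(2-oxoalkyl)-4-methoxy-2-pyranone and the doubly activated methylene closes onto the freed ester, forming the C8–C8a bond and the arene as a symmetric 2,6-dihydroxy-4-methoxyphenyl ketone. The precursor already holds the C5 methoxy group and the complete cis-disubstituted cyclohexenoyl unit, whose three stereocentres come from one Diels–Alder addition to (S)-5-methylfuran-2(5H)-one.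

Key step: step 10

Remark on stereochemistry: with C1 as the acyl-bearing ring carbon, the C5 methyl and the C6 side chain of the cyclohexene are cis; enolate trapping after conjugate addition to a cyclohexenone would give the trans isomer, so the relationship is taken from an endo cycloaddition to a cis-fused lactone.
Remark on groups: the pyranone O4 is carried as its methyl ether, which becomes the C5 methoxy group and makes selective phenol methylation unnecessary; the carbinol is carried as the TBDPS ether, which should tolerate the acid of the coumarin annulation.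
Remark on drawing: metalated and ionic species made in the flask are drawn in their simplest form; the coumarin is numbered in the usual way.

Step 1
Reactants: 1 (S)-but-3-yn-2-ol
Product: 3 (S)-4-hydroxypent-2-ynoic acid, via O,C-dilithiated alkynol 2 (not isolated)
Conditions: n-BuLi (2.2 equiv), THF, −78 → 0 °C; CO2, −78 °C → rt; 2 M HCl
Reagents that add atoms: carbon dioxide, O=C=O
Why: Double deprotonation gives the alkoxide–acetylide, whose carbon terminus is carboxylated by CO2 (acetylide carboxylation); the carbinol stereocentre is not touched.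

Step 2
Reactants: 3 (S)-4-hydroxypent-2-ynoic acid
Product: 5 (S)-5-methylfuran-2(5H)-one, via (2Z,4S)-4-hydroxypent-2-enoic acid 4 (not isolated)
Conditions: H2 (1 atm), Pd/CaCO3 poisoned with Pb(OAc)2, quinoline, EtOAc, rt; then TsOH (cat.), CH2Cl2, rt
Reagents that add atoms: none
Why: Lindlar semihydrogenation adds H2 syn to give the Z-alkene, whose cis-disposed hydroxyl and carboxyl groups lactonise to the butenolide; the stereocentre is retained.

Step 3
Reactants: 6 (2E,4E)-hexa-2,4-dienoic acid (sorbic acid)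
Product: 9 benzyl N-[(1E,3E)-penta-1,3-dien-1-yl]carbamate, via (2E,4E)-hexa-2,4-dienoyl azide 7 (not isolated), via (1E,3E)-1-isocyanatopenta-1,3-diene 8 (not isolated)
Conditions: (PhO)2P(O)N3, Et3N, toluene, rt; then BnOH, 4-tert-butylcatechol (cat.), 90 °C
Reagents that add atoms: diphenylphosphoryl azide, [N-]=[N+]=NP(=O)(Oc1ccccc1)Oc1ccccc1; benzyl alcohol, OCc1ccccc1
Why: Curtius rearrangement of the dienoyl azide keeps both E double bonds and the isocyanate is trapped by the alcohol, the standard entry to stereodefined 1-(acylamino)-1,3-dienes.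

Step 4
Reactants: 5 (S)-5-methylfuran-2(5H)-one; 9 benzyl N-[(1E,3E)-penta-1,3-dien-1-yl]carbamate
Product: 10 benzyl N-[(3S,3aR,4R,7S,7aR)-3,4-dimethyl-1-oxo-1,3,3a,4,7,7a-hexahydroisobenzofuran-7-yl]carbamate
Conditions: toluene, 4-tert-butylcatechol (cat.), 120 °C, sealed tube
Reagents that add atoms: none
Why: Thermal Diels–Alder reaction in which the nitrogen-bearing diene terminus bonds to the lactone alpha carbon (ortho rule for 1-donor dienes) and the methyl-bearing terminus to the beta carbon; the cyclic Z-dienophile gives the cis ring fusion, endo approach of the lactone carbonyl places the C4 methyl and the C7 nitrogen cis to the lactone, and attack anti to the butenolide methyl fixes C3a relative to C3 and so the absolute configuration.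

Step 5
Reactants: 10 benzyl N-[(3S,3aR,4R,7S,7aR)-3,4-dimethyl-1-oxo-1,3,3a,4,7,7a-hexahydroisobenzofuran-7-yl]carbamate
Product: 11 (3S,3aR,4R,7S,7aR)-7-amino-3,4-dimethylhexahydroisobenzofuran-1(3H)-one
Conditions: H2 (1 atm), Pd/C (10%), EtOAc–MeOH, rt
Reagents that add atoms: none
Why: Heterogeneous hydrogenation saturates the disubstituted alkene and hydrogenolyses the benzyl carbamate in the same operation; no stereocentre is changed.

Step 6
Reactants: 11 (3S,3aR,4R,7S,7aR)-7-amino-3,4-dimethylhexahydroisobenzofuran-1(3H)-one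
Product: 13 (3S,3aR,4R)-3,4-dimethyl-3a,4,5,6-tetrahydroisobenzofuran-1(3H)-one, via trimethylammonium iodide 12 (not isolated)
Conditions: MeI (excess), K2CO3, DMF, rt → 40 °C
Reagents that add atoms: none
Why: Exhaustive N-methylation gives the quaternary ammonium salt, which eliminates by the E1cB (Hofmann-type) pathway through the lactone enolate, so the double bond can only form between C7a and C7; C3a is not acidified and keeps its configuration.

Step 7
Reactants: 13 (3S,3aR,4R)-3,4-dimethyl-3a,4,5,6-tetrahydroisobenzofuran-1(3H)-one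
Product: 14 (5R,6R)-6-[(1S)-1-hydroxyethyl]-N-methoxy-N,5-dimethylcyclohex-1-ene-1-carboxamide
Conditions: Me(MeO)NH·HCl (3 equiv), AlMe3 (3 equiv), CH2Cl2, 0 °C → rt; aq. KNaC4H4O6
Reagents that add atoms: N,O-dimethylhydroxylamine hydrochloride, CNOC.Cl
Why: Weinreb aminolysis, in which the aluminium amide opens the lactone by acyl substitution without touching the stereocentres; the crude hydroxy amide is silylated at once to forestall relactonisation.

Step 8
Reactants: 14 (5R,6R)-6-[(1S)-1-hydroxyethyl]-N-methoxy-N,5-dimethylcyclohex-1-ene-1-carboxamide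
Product: 15 (5R,6R)-6-[(1S)-1-(tert-butyldiphenylsilyloxy)ethyl]-N-methoxy-N,5-dimethylcyclohex-1-ene-1-carboxamide
Conditions: TBDPSOTf, 2,6-lutidine, CH2Cl2, −20 °C → rt
Reagents that add atoms: tert-butyldiphenylsilyl trifluoromethanesulfonate, CC(C)(C)[Si](OS(=O)(=O)C(F)(F)F)(c1ccccc1)c1ccccc1
Why: Silyl triflate silylation of the secondary alcohol, fast enough at low temperature to outrun relactonisation; TBDPS should survive methoxide and mild Lewis acid and leaves with fluoride.

Step 9
Reactants: 15 (5R,6R)-6-[(1S)-1-(tert-butyldiphenylsilyloxy)ethyl]-N-methoxy-N,5-dimethylcyclohex-1-ene-1-carboxamide; 16 4-methoxy-6-methyl-2H-pyran-2-one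
Product: 18 6-{2-[(5R,6R)-6-((1S)-1-(tert-butyldiphenylsilyloxy)ethyl)-5-methylcyclohex-1-en-1-yl]-2-oxoethyl}-4-methoxy-2H-pyran-2-one, via 6-(lithiomethyl)-4-methoxy-2H-pyran-2-one 17 (not isolated)
Conditions: 16 (1.6 equiv), LiN(iPr)2 (1.6 equiv), THF, −78 °C; then 15, −78 → −20 °C; aq. NH4Cl
Reagents that add atoms: none
Why: Claisen-type C-acylation in which the lithium dienolate of the pyranone methyl group adds 1,2 to the alpha-branched Weinreb amide, and the chelated tetrahedral intermediate prevents a second addition.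

Step 10
Reactants: 18 6-{2-[(5R,6R)-6-((1S)-1-(tert-butyldiphenylsilyloxy)ethyl)-5-methylcyclohex-1-en-1-yl]-2-oxoethyl}-4-methoxy-2H-pyran-2-one
Product: 20 [(5R,6R)-6-((1S)-1-(tert-butyldiphenylsilyloxy)ethyl)-5-methylcyclohex-1-en-1-yl](2,6-dihydroxy-4-methoxyphenyl)methanone, via open-chain methoxy-enoate diketone 19 (not isolated)
Conditions: Mg(OMe)2 (6 equiv), MeOH, 65 °C; then cold 1 M HCl
Reagents that add atoms: none
Why: Methoxide adds to C2 of the pyranone and opens it to the magnesium-chelated 3-methoxy-5,7-dioxohept-2-enoate 19, in which the ester and the diketone stay cis across the enol ether double bond inherited from the ring. The carbanion between the two ketones attacks the ester carbonyl, methoxide leaves, and the cyclohexadienone enolises to the arene. The closest known reaction is the Mg(OMe)2-mediated Claisen ring transformation of 6-(2-oxoalkyl)-4-hydroxy-2-pyranones into acylphloroglucinols, here run on the 4-O-methyl ether. The one ring closes in 6-exo-trig mode (enolate carbon onto the exocyclic ester C=O); no stereocentre is formed, and the existing ones are not adjacent to any site that is enolised. The step needs C-acylation in preference to aldol folding, O-cyclisation to a 4-pyranone or addition of the new phenoxide to the enone: the enol ether removes the nucleophilic C2 that aldol folding would need, magnesium chelation of the 1,3-diketone favours the carbon nucleophile, and the alpha-branched ring enone with its neighbouring C6 substituent is a poor Michael acceptor.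

Step 11
Reactants: 20 [(5R,6R)-6-((1S)-1-(tert-butyldiphenylsilyloxy)ethyl)-5-methylcyclohex-1-en-1-yl](2,6-dihydroxy-4-methoxyphenyl)methanone; 21 ethyl 2-methylacetoacetate
Product: 22 8-{[(5R,6R)-6-((1S)-1-(tert-butyldiphenylsilyloxy)ethyl)-5-methylcyclohex-1-en-1-yl]carbonyl}-7-hydroxy-5-methoxy-3,4-dimethyl-2H-chromen-2-one
Conditions: 21 (3 equiv), Sc(OTf)3 (10 mol %), toluene, 80 °C
Reagents that add atoms: none
Why: Pechmann condensation (hydroxyalkylation of the ring carbon between OH and OMe by the ketone of 21, lactonisation with the neighbouring phenol, dehydration); the two hydroxyls and the two free ring carbons of 20 are equivalent, so only one coumarin can form.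

Step 12
Reactants: 22 8-{[(5R,6R)-6-((1S)-1-(tert-butyldiphenylsilyloxy)ethyl)-5-methylcyclohex-1-en-1-yl]carbonyl}-7-hydroxy-5-methoxy-3,4-dimethyl-2H-chromen-2-one; 23 1-bromo-3-methylbut-2-ene
Product: 25 8-{[(5R,6R)-6-((1S)-1-(tert-butyldiphenylsilyloxy)ethyl)-5-methylcyclohex-1-en-1-yl]carbonyl}-7-hydroxy-5-methoxy-3,4-dimethyl-6-(3-methylbut-2-en-1-yl)-2H-chromen-2-one, via sodium phenoxide 24 (not isolated)
Conditions: NaH (1.1 equiv), toluene, 0 °C; then 23 (1.2 equiv), rt
Reagents that add atoms: none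
Why: C-alkylation of an ambident phenoxide, where the tight sodium chelate between O7 and the C8 carbonyl in a non-polar medium disfavours O-alkylation and C6, the only free ortho carbon, attacks the primary allylic bromide by SN2.

Step 13
Reactants: 25 8-{[(5R,6R)-6-((1S)-1-(tert-butyldiphenylsilyloxy)ethyl)-5-methylcyclohex-1-en-1-yl]carbonyl}-7-hydroxy-5-methoxy-3,4-dimethyl-6-(3-methylbut-2-en-1-yl)-2H-chromen-2-one
Product: 26 7-hydroxy-8-{[(5R,6R)-6-((1S)-1-hydroxyethyl)-5-methylcyclohex-1-en-1-yl]carbonyl}-5-methoxy-3,4-dimethyl-6-(3-methylbut-2-en-1-yl)-2H-chromen-2-one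
Conditions: TBAF, AcOH, THF, rt → 40 °C
Reagents that add atoms: none
Why: Fluoride-induced cleavage of the silyl ether, buffered with acetic acid so that the phenol stays protonated and cannot add to the enone; the product is the target.

**Compound list**

1 | (S)-but-3-yn-2-ol | C[C@H](O)C#C | starting material
2 | O,C-dilithiated (S)-but-3-yn-2-ol (not isolated) | [Li]C#C[C@H](C)O[Li] | intermediate
3 | (S)-4-hydroxypent-2-ynoic acid | C[C@H](O)C#CC(=O)O | intermediate
4 | (2Z,4S)-4-hydroxypent-2-enoic acid (not isolated) | C[C@H](O)/C=C\C(=O)O | intermediate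
5 | (S)-5-methylfuran-2(5H)-one | O=C1O[C@@H](C)C=C1 | intermediate
6 | (2E,4E)-hexa-2,4-dienoic acid | C/C=C/C=C/C(=O)O | starting material
7 | (2E,4E)-hexa-2,4-dienoyl azide (not isolated) | C/C=C/C=C/C(=O)N=[N+]=[N-] | intermediate
8 | (1E,3E)-1-isocyanatopenta-1,3-diene (not isolated) | C/C=C/C=C/N=C=O | intermediate
9 | benzyl N-[(1E,3E)-penta-1,3-dien-1-yl]carbamate | C/C=C/C=C/NC(=O)OCc1ccccc1 | intermediate
10 | benzyl N-[(3S,3aR,4R,7S,7aR)-3,4-dimethyl-1-oxo-1,3,3a,4,7,7a-hexahydroisobenzofuran-7-yl]carbamate | O=C1O[C@@H](C)[C@@H]2[C@H](C)C=C[C@H](NC(=O)OCc3ccccc3)[C@H]12 | intermediate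
11 | (3S,3aR,4R,7S,7aR)-7-amino-3,4-dimethylhexahydroisobenzofuran-1(3H)-one | O=C1O[C@@H](C)[C@@H]2[C@H](C)CC[C@H](N)[C@H]12 | intermediate
12 | (3S,3aR,4R,7S,7aR)-N,N,N,3,4-pentamethyl-1-oxooctahydroisobenzofuran-7-aminium iodide (not isolated) | O=C1O[C@@H](C)[C@@H]2[C@H](C)CC[C@H]([N+](C)(C)C)[C@H]12.[I-] | intermediate
13 | (3S,3aR,4R)-3,4-dimethyl-3a,4,5,6-tetrahydroisobenzofuran-1(3H)-one | O=C1O[C@@H](C)[C@@H]2[C@H](C)CCC=C12 | intermediate
14 | (5R,6R)-6-[(1S)-1-hydroxyethyl]-N-methoxy-N,5-dimethylcyclohex-1-ene-1-carboxamide | CON(C)C(=O)C1=CCC[C@@H](C)[C@H]1[C@H](C)O | intermediate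
15 | (5R,6R)-6-[(1S)-1-(tert-butyldiphenylsilyloxy)ethyl]-N-methoxy-N,5-dimethylcyclohex-1-ene-1-carboxamide | CON(C)C(=O)C1=CCC[C@@H](C)[C@H]1[C@H](C)O[Si](c1ccccc1)(c1ccccc1)C(C)(C)C | intermediate
16 | 4-methoxy-6-methyl-2H-pyran-2-one | COc1cc(C)oc(=O)c1 | starting material
17 | 6-(lithiomethyl)-4-methoxy-2H-pyran-2-one (not isolated) | [Li]Cc1cc(OC)cc(=O)o1 | intermediate
18 | 6-{2-[(5R,6R)-6-((1S)-1-(tert-butyldiphenylsilyloxy)ethyl)-5-methylcyclohex-1-en-1-yl]-2-oxoethyl}-4-methoxy-2H-pyran-2-one | O=c1cc(OC)cc(CC(=O)C2=CCC[C@@H](C)[C@H]2[C@H](C)O[Si](c2ccccc2)(c2ccccc2)C(C)(C)C)o1 | intermediate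
19 | methyl (2E)-7-[(5R,6R)-6-((1S)-1-(tert-butyldiphenylsilyloxy)ethyl)-5-methylcyclohex-1-en-1-yl]-3-methoxy-5,7-dioxohept-2-enoate, present as its magnesium enolate (not isolated) | COC(=O)/C=C(/OC)CC(=O)CC(=O)C1=CCC[C@@H](C)[C@H]1[C@H](C)O[Si](c1ccccc1)(c1ccccc1)C(C)(C)C | intermediate
20 | [(5R,6R)-6-((1S)-1-(tert-butyldiphenylsilyloxy)ethyl)-5-methylcyclohex-1-en-1-yl](2,6-dihydroxy-4-methoxyphenyl)methanone | COc1cc(O)c(C(=O)C2=CCC[C@@H](C)[C@H]2[C@H](C)O[Si](c2ccccc2)(c2ccccc2)C(C)(C)C)c(O)c1 | intermediate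
21 | ethyl 2-methylacetoacetate | CCOC(=O)C(C)C(C)=O | starting material
22 | 8-{[(5R,6R)-6-((1S)-1-(tert-butyldiphenylsilyloxy)ethyl)-5-methylcyclohex-1-en-1-yl]carbonyl}-7-hydroxy-5-methoxy-3,4-dimethyl-2H-chromen-2-one | COc1cc(O)c(C(=O)C2=CCC[C@@H](C)[C@H]2[C@H](C)O[Si](c2ccccc2)(c2ccccc2)C(C)(C)C)c2oc(=O)c(C)c(C)c12 | intermediate
23 | 1-bromo-3-methylbut-2-ene | CC(C)=CCBr | starting material
24 | sodium 7-phenoxide of 22 (not isolated) | COc1cc([O-])c(C(=O)C2=CCC[C@@H](C)[C@H]2[C@H](C)O[Si](c2ccccc2)(c2ccccc2)C(C)(C)C)c2oc(=O)c(C)c(C)c12.[Na+] | intermediate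
25 | 8-{[(5R,6R)-6-((1S)-1-(tert-butyldiphenylsilyloxy)ethyl)-5-methylcyclohex-1-en-1-yl]carbonyl}-7-hydroxy-5-methoxy-3,4-dimethyl-6-(3-methylbut-2-en-1-yl)-2H-chromen-2-one | COc1c(CC=C(C)C)c(O)c(C(=O)C2=CCC[C@@H](C)[C@H]2[C@H](C)O[Si](c2ccccc2)(c2ccccc2)C(C)(C)C)c2oc(=O)c(C)c(C)c12 | intermediate
26 | 7-hydroxy-8-{[(5R,6R)-6-((1S)-1-hydroxyethyl)-5-methylcyclohex-1-en-1-yl]carbonyl}-5-methoxy-3,4-dimethyl-6-(3-methylbut-2-en-1-yl)-2H-chromen-2-one | COc1c(CC=C(C)C)c(O)c(C(=O)C2=CCC[C@@H](C)[C@H]2[C@H](C)O)c2oc(=O)c(C)c(C)c12 | target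

**Step count and risks**

Total steps: 13. Longest linear sequence: 12 (steps 1, 2, 4–13); step 3 is a one-step branch.

Steps most likely to fail:

1. Step 10. The ring-opened chain may reclose to the pyranone or fold through oxygen to a 4-pyranone, or the new phenoxide may add to the enone. Fallback from 15, returning at 20: the aryl–acyl bond is made by organolithium acylation instead. Commercial 5-methoxybenzene-1,3-diol is protected with MOMCl and iPr2NEt as 1-methoxy-3,5-bis(methoxymethoxy)benzene F1. n-BuLi (THF, 0 °C) should metalate F1 between the two acetal oxygens to give [4-methoxy-2,6-bis(methoxymethoxy)phenyl]lithium F2. Addition of F2 to Weinreb amide 15 gives [(5R,6R)-6-((1S)-1-(tert-butyldiphenylsilyloxy)ethyl)-5-methylcyclohex-1-en-1-yl][4-methoxy-2,6-bis(methoxymethoxy)phenyl]methanone F3, and HCl (cat.) in MeOH at 40 °C removes both acetals to give 20.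

2. Step 12. O-alkylation may outrun C-alkylation, or the phenoxide may cyclise onto the enone under base. Fallback from 22, returning at 25: the prenyl group is transferred from oxygen by a sigmatropic shift. 22 is O-alkylated with 3-chloro-3-methylbut-1-yne (K2CO3, KI, CuI cat., acetone) to the 7-O-(2-methylbut-3-yn-2-yl) ether F4. Semihydrogenation over Pd/CaCO3 poisoned with Pb(OAc)2 gives the 7-O-(2-methylbut-3-en-2-yl) ether F5. Heating in toluene at 110 °C should then move the allyl group by aromatic Claisen rearrangement, with allylic inversion, to C6 and give 25.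

3. Step 11. The Lewis acid may remove the silyl ether or cyclise a phenol onto the enone before annulation is complete, or substitution on the acyl-deactivated ring may be too slow. Fallback from 20, returning at 22: ester formation and ring closure are separated. Heating 20 with tert-butyl 2-methyl-3-oxobutanoate in toluene at 110 °C (acylketene transfer, neutral) gives the mono-aryl ester 2-{[(5R,6R)-6-((1S)-1-(tert-butyldiphenylsilyloxy)ethyl)-5-methylcyclohex-1-en-1-yl]carbonyl}-3-hydroxy-5-methoxyphenyl 2-methyl-3-oxobutanoate F6. Brief treatment with MsOH (cat.) in CH2Cl2 at 0 °C should close the lactone ring by intramolecular hydroxyalkylation and dehydration to 22.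

Further compounds

F1 | step 10 | 1-methoxy-3,5-bis(methoxymethoxy)benzene | COCOc1cc(OC)cc(OCOC)c1
F2 | step 10 | [4-methoxy-2,6-bis(methoxymethoxy)phenyl]lithium | [Li]c1c(OCOC)cc(OC)cc1OCOC
F3 | step 10 | [(5R,6R)-6-((1S)-1-(tert-butyldiphenylsilyloxy)ethyl)-5-methylcyclohex-1-en-1-yl][4-methoxy-2,6-bis(methoxymethoxy)phenyl]methanone | COCOc1cc(OC)cc(OCOC)c1C(=O)C1=CCC[C@@H](C)[C@H]1[C@H](C)O[Si](c1ccccc1)(c1ccccc1)C(C)(C)C
F4 | step 12 | 8-{[(5R,6R)-6-((1S)-1-(tert-butyldiphenylsilyloxy)ethyl)-5-methylcyclohex-1-en-1-yl]carbonyl}-5-methoxy-3,4-dimethyl-7-[(2-methylbut-3-yn-2-yl)oxy]-2H-chromen-2-one | COc1cc(OC(C)(C)C#C)c(C(=O)C2=CCC[C@@H](C)[C@H]2[C@H](C)O[Si](c2ccccc2)(c2ccccc2)C(C)(C)C)c2oc(=O)c(C)c(C)c12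
F5 | step 12 | 8-{[(5R,6R)-6-((1S)-1-(tert-butyldiphenylsilyloxy)ethyl)-5-methylcyclohex-1-en-1-yl]carbonyl}-5-methoxy-3,4-dimethyl-7-[(2-methylbut-3-en-2-yl)oxy]-2H-chromen-2-one | COc1cc(OC(C)(C)C=C)c(C(=O)C2=CCC[C@@H](C)[C@H]2[C@H](C)O[Si](c2ccccc2)(c2ccccc2)C(C)(C)C)c2oc(=O)c(C)c(C)c12
F6 | step 11 | 2-{[(5R,6R)-6-((1S)-1-(tert-butyldiphenylsilyloxy)ethyl)-5-methylcyclohex-1-en-1-yl]carbonyl}-3-hydroxy-5-methoxyphenyl 2-methyl-3-oxobutanoate (labile alpha carbon of the keto ester undefined) | COc1cc(O)c(C(=O)C2=CCC[C@@H](C)[C@H]2[C@H](C)O[Si](c2ccccc2)(c2ccccc2)C(C)(C)C)c(OC(=O)C(C)C(C)=O)c1
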